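## Retrosynthetic overview
1. Feature: the phenol ring reads C1(OH), C2(Br), C3(H), C4(Br), C5(H), C6(pyrrol-2-yl). The run C2–C5 (Br, H, Br, H) is the diene C3–C6 of 3,5-dibromo-2-pyrone, and the pair C1/C6 (O, pyrrolyl) is an alkynyl ether.
2. Endgame disconnections: the phenol O–CH3 bond, the three pyrrole C–Br bonds (C3, C4, C5) and the N–sulfonyl bond.
3. Key disconnection: C1–C2 and C5–C6 of the benzene ring, by Diels–Alder addition and loss of CO2, back to 3,5-dibromo-2-pyrone and 2-(methoxyethynyl)-1-tosylpyrrole.
4. The alkyne comes from 2-iodo-1-tosylpyrrole and methoxyethynylzinc chloride (Negishi coupling). The pyrone comes from coumalic acid (bromodecarboxylation).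
5. Ring order: the pyrrole ring is bought. The pyrone ring is bought and becomes the benzene ring in the key step, which is the only ring-forming event.

Key step: step 5

Remark 1: the alkynyl ether is carried as the methyl ether, not the more easily bought ethyl ether, because 1-ethoxyalkynes lose ethene by a retro-ene reaction (giving ketenes) near the temperature the cycloaddition is expected to need, and a methyl ether has no β-hydrogen.
Remark 2: where one reagent puts several bromine atoms on the same ring in one operation (steps 1 and 7), the partly brominated species are transient members of a mixture whose order of formation is not fixed, so they are not numbered.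

## Route

Step 1
Reactants: 1 coumalic acid (2-oxo-2H-pyran-5-carboxylic acid)
Product: 2 3,5-dibromo-2H-pyran-2-one
Conditions: NBS (2.5 equiv), Bu4NBr (5 mol %), CHCl3, 50 °C
Reagents that add atoms: N-bromosuccinimide, O=C1CCC(=O)N1Br
Why: Hunsdiecker-type ipso-bromodecarboxylation at C5 and electrophilic bromination at C3 address the two pyrone positions that are conjugated with the ring oxygen, and this one-flask conversion is a known preparation of the dibromopyrone.

Step 2
Reactants: 3 pyrrole
Product: 4 1-tosyl-1H-pyrrole
Conditions: TsCl (1.1 equiv), 50% aq NaOH, Bu4NHSO4 (5 mol %), CH2Cl2, 0 °C to rt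
Reagents that add atoms: p-toluenesulfonyl chloride, Cc1ccc(cc1)S(=O)(=O)Cl
Why: Phase-transfer N-sulfonylation of the pyrrolide anion is standard and takes place at nitrogen, and the sulfonyl group later directs the metalation and tames the pyrrole.

Step 3
Reactants: 4 1-tosyl-1H-pyrrole
Product: 6 2-iodo-1-tosyl-1H-pyrrole, via 2-lithio-1-tosylpyrrole 5 (not isolated)
Conditions: LiN(iPr)2 (1.2 equiv), THF, −78 °C; I2 (1.3 equiv), −78 °C to rt; aq Na2S2O3
Reagents that add atoms: iodine, II
Why: In this directed metalation the sulfonyl group acidifies and coordinates at H-2, the hindered amide base does not attack sulfur, and iodinolysis of the 2-lithio species should give a 2-iodopyrrole that the acceptor on nitrogen makes stable enough to handle.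

Step 4
Reactants: 6 2-iodo-1-tosyl-1H-pyrrole; 7 2-chloro-1,1-dimethoxyethane (chloroacetaldehyde dimethyl acetal)
Product: 10 2-(methoxyethynyl)-1-tosyl-1H-pyrrole, via lithium methoxyacetylide 8 (not isolated), via methoxyethynylzinc chloride 9 (not isolated)
Conditions: 7 (2 equiv), LiNEt2 (from Et2NH and n-BuLi, 3 equiv per 7), THF, 0 °C; ZnCl2 (2 equiv per 7), 0 °C; then 6, Pd(PPh3)4 (5 mol %), THF, rt; aq NaHCO3, basic Al2O3
Reagents that add atoms: none
Why: Threefold base treatment of a chloroacetal (loss of methanol, loss of HCl, deprotonation) is the classical in-flask source of lithium alkoxyacetylides, and Negishi coupling of alkoxyethynylzinc chlorides with aryl iodides under zerovalent palladium at room temperature is a known route to aryl alkynyl ethers; the excess ZnCl2 binds methoxide so that the N-tosyl group is spared.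

Step 5
Reactants: 2 3,5-dibromo-2H-pyran-2-one; 10 2-(methoxyethynyl)-1-tosyl-1H-pyrrole
Product: 12 2-(3,5-dibromo-2-methoxyphenyl)-1-tosyl-1H-pyrrole, via bridged bicyclic lactone 11 (not isolated)
Conditions: 2 (1.5 equiv), PhMe (1 M), NaHCO3 (solid), sealed tube, 110 °C, −CO2
Reagents that add atoms: none
Why: The electron-poor diene C3=C4–C5=C6 of 2 (LUMO lowered by the lactone carbonyl and both bromines) and the electron-rich triple bond of 10 combine in an inverse-electron-demand Diels–Alder reaction, a one-step, asynchronous, intermolecular [4+2] ring closure of the six-membered carbocycle in which the bond from the pyrrole-bearing alkyne carbon to pyrone C6 runs ahead of the bond from the methoxy-bearing carbon to C3. The adduct 11 is a 2-oxabicyclo[2.2.2]octa-5,7-dien-3-one that should not survive at 110 °C: retro-[4+2] loss of its O–C(=O) bridge as CO2 is driven by aromatisation and leaves the benzene ring with C1–C2 and C5–C6 newly made and OMe, Br, H, Br, H and pyrrolyl in the order of the target. The reaction type is the known thermal 2-pyrone/alkyne cycloaddition–decarboxylation, which has been run with donor alkynes such as ynamines and silyl ynol ethers, and 2 is known to take up enol ethers with the oxygen-bearing carbon at C3; this pair of partners is a new application and carries the main risk of the route. Regioselectivity is the only selectivity required: the methoxy lone pair makes the distal alkyne carbon the nucleophilic one, which matches C6, the vinylogous acceptor end of the pyrone; the sulfonyl group weakens the opposing push of the pyrrole; and sterics agree, since the bulky pyrrolyl carbon meets the C6–H terminus and the slim methoxy carbon meets C3–Br. No stereocentre has to be controlled, because the two bridgehead centres of racemic 11 vanish on aromatisation. The methyl ether tolerates the heating without retro-ene collapse to a ketene, the sulfonyl group lowers the π-donor power of the pyrrole enough that it stays a spectator, and NaHCO3 takes up traces of HBr that would hydrate the alkynyl ether.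

Step 6
Reactants: 12 2-(3,5-dibromo-2-methoxyphenyl)-1-tosyl-1H-pyrrole
Product: 13 2-(3,5-dibromo-2-methoxyphenyl)-1H-pyrrole
Conditions: KOH (5 equiv), MeOH/THF/H2O, 60 °C
Reagents that add atoms: none
Why: In this basic sulfonamide cleavage hydroxide attacks sulfur and expels the pyrrolide, a good leaving group, while the unactivated aryl bromides and the methyl ether are inert to aqueous alkali.

Step 7
Reactants: 13 2-(3,5-dibromo-2-methoxyphenyl)-1H-pyrrole
Product: 14 2,3,4-tribromo-5-(3,5-dibromo-2-methoxyphenyl)-1H-pyrrole
Conditions: NBS (3.05 equiv), THF, −78 °C to rt, dark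
Reagents that add atoms: N-bromosuccinimide, O=C1CCC(=O)N1Br
Why: In this electrophilic aromatic substitution the free NH-pyrrole is far more nucleophilic than the dibromoanisole ring, whose only open positions are meta to the methoxy group, so three equivalents of NBS should fill pyrrole C5, C4 and C3 and then stop.

Step 8
Reactants: 14 2,3,4-tribromo-5-(3,5-dibromo-2-methoxyphenyl)-1H-pyrrole
Product: 16 pentabromopseudilin (2,4-dibromo-6-(3,4,5-tribromo-1H-pyrrol-2-yl)phenol), via aryloxydibromoborane 15 (not isolated)
Conditions: BBr3 (3 equiv), CH2Cl2, −78 °C to rt; H2O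
Reagents that add atoms: none
Why: In this Lewis-acid aryl methyl ether cleavage BBr3 binds the ether oxygen, bromide removes the methyl group by SN2 attack and water hydrolyses the B–O bond, while the electron-poor tribromopyrrole should tolerate the acidic medium.

## Compound list
1 | coumalic acid | O=C(O)C1=COC(=O)C=C1 | starting material
2 | 3,5-dibromo-2H-pyran-2-one | O=C1OC=C(Br)C=C1Br | intermediate
3 | pyrrole | c1cc[nH]c1 | starting material
4 | 1-tosyl-1H-pyrrole | Cc1ccc(cc1)S(=O)(=O)n1cccc1 | intermediate
5 | 2-lithio-1-tosylpyrrole (not isolated) | [Li]c1cccn1S(=O)(=O)c1ccc(C)cc1 | intermediate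
6 | 2-iodo-1-tosyl-1H-pyrrole | Ic1cccn1S(=O)(=O)c1ccc(C)cc1 | intermediate
7 | 2-chloro-1,1-dimethoxyethane | COC(CCl)OC | starting material
8 | lithium methoxyacetylide (not isolated) | [Li]C#COC | intermediate
9 | methoxyethynylzinc chloride (not isolated) | Cl[Zn]C#COC | intermediate
10 | 2-(methoxyethynyl)-1-tosyl-1H-pyrrole | COC#Cc1cccn1S(=O)(=O)c1ccc(C)cc1 | intermediate
11 | 4,6-dibromo-8-methoxy-7-(1-tosyl-1H-pyrrol-2-yl)-2-oxabicyclo[2.2.2]octa-5,7-dien-3-one (racemic, bridgeheads fixed by the bicycle, not isolated) | O=C1OC2C(Br)=CC1(Br)C(OC)=C2c1cccn1S(=O)(=O)c1ccc(C)cc1 | intermediate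
12 | 2-(3,5-dibromo-2-methoxyphenyl)-1-tosyl-1H-pyrrole | COc1c(Br)cc(Br)cc1-c1cccn1S(=O)(=O)c1ccc(C)cc1 | intermediate
13 | 2-(3,5-dibromo-2-methoxyphenyl)-1H-pyrrole | COc1c(Br)cc(Br)cc1-c1ccc[nH]1 | intermediate
14 | 2,3,4-tribromo-5-(3,5-dibromo-2-methoxyphenyl)-1H-pyrrole | COc1c(Br)cc(Br)cc1-c1[nH]c(Br)c(Br)c1Br | intermediate
15 | dibromo[2,4-dibromo-6-(3,4,5-tribromo-1H-pyrrol-2-yl)phenoxy]borane (not isolated) | BrB(Br)Oc1c(Br)cc(Br)cc1-c1[nH]c(Br)c(Br)c1Br | intermediate
16 | pentabromopseudilin (achiral, no stereocentre) | Oc1c(Br)cc(Br)cc1-c1[nH]c(Br)c(Br)c1Br | target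

## Step count and risks
Total steps: 8. Longest linear sequence: 7 (steps 2–8, from pyrrole).

**1. Step 5.** The cycloaddition of a fully substituted donor alkyne may be slower than thermal oligomerisation or adventitious hydration of the alkynyl ether, and donation from the pyrrole may erode the regioselectivity.

The fallback sets out from 4 and comes back at 12. In it the benzene ring is bought instead of built.
- Commercial 2,4-dibromophenol is iodinated at its only free ortho position (N-iodosuccinimide, cat. TsOH, MeCN) to 2,4-dibromo-6-iodophenol F1.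
- F1 is O-methylated (MeI, K2CO3, acetone) to 1,5-dibromo-3-iodo-2-methoxybenzene F2.
- Compound 4 is lithiated as in step 3 to 5 and transmetalated with ZnCl2 to (1-tosyl-1H-pyrrol-2-yl)zinc chloride F3.
- F3 is joined to F2 by Negishi coupling (Pd(PPh3)4, THF, rt). Oxidative addition takes the C–I bond ahead of both C–Br bonds, and the product is 12.

**2. Step 4.** The acetylide may be generated incompletely, amine and methoxide may interfere with transmetalation, the sulfonyl group may be lost to alkoxide, and the product may be hydrated on work-up or chromatography.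

The fallback sets out from 4 (through 5) and comes back at 10. The triple bond is made by elimination rather than by coupling.
- Compound 5 is acylated with commercial N,2-dimethoxy-N-methylacetamide (Weinreb ketone synthesis) to 2-methoxy-1-(1-tosyl-1H-pyrrol-2-yl)ethan-1-one F4.
- LiN(SiMe3)2 and PhNTf2 (THF/DMPU, −78 °C) trap the chelated enolate as (Z)-2-methoxy-1-(1-tosyl-1H-pyrrol-2-yl)vinyl trifluoromethanesulfonate F5.
- KOtBu (THF, −78 °C) removes the vinylic hydrogen anti to the triflate and gives 10. This α-alkoxy ketone to enol triflate to alkynyl ether sequence is known.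

**3. Step 7.** Bromination may be incomplete or unselective, and partly brominated NH-pyrroles may decompose by oxidation or by acid.

The fallback sets out from 13 and comes back at 16. The order of the last two operations is inverted.
- BBr3 (CH2Cl2, −78 °C to 0 °C) converts 13 through dibromo[2,4-dibromo-6-(1H-pyrrol-2-yl)phenoxy]borane F6, which is hydrolysed on work-up to 2,4-dibromo-6-(1H-pyrrol-2-yl)phenol F7.
- Pyridinium tribromide (3 equiv, EtOH, 0 °C to rt) then brominates F7. Both ortho positions and the para position of the phenol are occupied, so only the pyrrole is attacked, and the product is 16 directly.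

## Further compounds
F1 | step 5 | 2,4-dibromo-6-iodophenol | Oc1c(Br)cc(Br)cc1I
F2 | step 5 | 1,5-dibromo-3-iodo-2-methoxybenzene | COc1c(Br)cc(Br)cc1I
F3 | step 5 | (1-tosyl-1H-pyrrol-2-yl)zinc chloride | Cl[Zn]c1cccn1S(=O)(=O)c1ccc(C)cc1
F4 | step 4 | 2-methoxy-1-(1-tosyl-1H-pyrrol-2-yl)ethan-1-one | COCC(=O)c1cccn1S(=O)(=O)c1ccc(C)cc1
F5 | step 4 | (Z)-2-methoxy-1-(1-tosyl-1H-pyrrol-2-yl)vinyl trifluoromethanesulfonate | CO/C=C(\OS(=O)(=O)C(F)(F)F)c1cccn1S(=O)(=O)c1ccc(C)cc1
F6 | step 7 | dibromo[2,4-dibromo-6-(1H-pyrrol-2-yl)phenoxy]borane | BrB(Br)Oc1c(Br)cc(Br)cc1-c1ccc[nH]1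
F7 | step 7 | 2,4-dibromo-6-(1H-pyrrol-2-yl)phenol | Oc1c(Br)cc(Br)cc1-c1ccc[nH]1
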